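With the ring numbered from the acetoxy carbon (C1 OAc, C2 OMe, C4 OH, C6 side chain), the cyclohexa-2,5-dienol is a divinyl carbinol held in a ring: the bis-allylic C4 sits between the C2=C3 methyl enol ether and the C5=C6 alkene. The route therefore cuts out the C4–C5 unit as acrolein. In the key step an acyclic C3–C2–C1–C6 fragment, an (E)-β-iodo enol ether that also carries a 1,1-disubstituted alkene and both acetates, is joined to acrolein by chromium/nickel-mediated alkenylation (C3–C4 bond, C4 stereocentre) and closed in the same flask by ring-closing metathesis (C5=C6 bond), releasing the acid-labile dienol last.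

Key step: step 9

Remark: the sense of induction of each chiral promoter (steps 1, 6 and 9) is taken by analogy; the enantiomer of catalyst or ligand that gives the configuration drawn is to be used.

Step 1
Reactants: 1 tetradecanal; 2 allenylboronic acid pinacol ester
Product: 3 (R)-heptadec-1-yn-4-ol
Conditions: 2 (1.3 equiv), (S)-3,3′-bis(2,4,6-triisopropylphenyl)-1,1′-binaphthyl-2,2′-diyl hydrogen phosphate (5 mol %), 4 Å MS, toluene, −20 °C; aq. NaHCO3
Reagents that add atoms: none
Why: chiral phosphoric acid-catalysed propargylboration, in which the allenylboronate adds through a closed six-membered SE2′ transition state with one aldehyde face shielded, should give the homopropargylic alcohol and set the side-chain carbinol as (R).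

Step 2
Reactants: 3 (R)-heptadec-1-yn-4-ol
Product: 4 (R)-heptadec-1-yn-4-yl acetate
Conditions: Ac2O, pyridine, DMAP (cat.), CH2Cl2, 0 °C to rt
Reagents that add atoms: acetic anhydride CC(=O)OC(C)=O
Why: standard acylation of a secondary alcohol that does not touch the stereocentre.

Step 3
Reactants: 4 (R)-heptadec-1-yn-4-yl acetate
Product: 5 (R)-2-iodoheptadec-1-en-4-yl acetate
Conditions: NaI, Me3SiCl, H2O (0.5 equiv), MeCN, 0 °C to rt
Reagents that add atoms: sodium iodide [Na+].[I-]
Why: Markovnikov hydroiodination of the terminal alkyne by hydrogen iodide made in the flask should give the 2-iodo-1-alkene without forming a stereocentre, the ester surviving the short, cold exposure.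

Step 4
Reactants: 6 (E)-2-(trimethylsilyl)vinylboronic acid pinacol ester
Product: 7 (E)-(2-methoxyvinyl)trimethylsilane
Conditions: Cu(OAc)2 (2 equiv), Et3N, MeOH, 4 Å MS, rt
Reagents that add atoms: methanol CO
Why: Chan–Lam-type copper-promoted C–O coupling of an alkenylboronate with an alcohol proceeds with retention of the (E) geometry and leaves the C–Si bond untouched.

Step 5
Reactants: 7 (E)-(2-methoxyvinyl)trimethylsilane
Product: 9 (E)-2-methoxy-3-(trimethylsilyl)prop-2-enal, via α-methoxyvinyllithium 8 (not isolated)
Conditions: t-BuLi (1.2 equiv), THF, −78 to −20 °C; DMF, −78 to 0 °C; pH 7 buffer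
Reagents that add atoms: N,N-dimethylformamide CN(C)C=O
Why: oxygen-directed α-lithiation of the vinyl ether gives a configurationally stable vinyllithium that is formylated with retention, so the formyl group ends cis to silicon.

Step 6
Reactants: 5 (R)-2-iodoheptadec-1-en-4-yl acetate; 9 (E)-2-methoxy-3-(trimethylsilyl)prop-2-enal
Product: 10 (R)-2-[(1S,2E)-1-hydroxy-2-methoxy-3-(trimethylsilyl)prop-2-en-1-yl]heptadec-1-en-4-yl acetate
Conditions: CrCl2 (3.5 equiv), (S)-N-[2-(4-isopropyl-4,5-dihydro-1,3-oxazol-2-yl)-6-methylphenyl]methanesulfonamide (3.9 equiv), Et3N, THF, rt; then NiCl2 (5 mol %), 5, 9 (1.5 equiv), rt; aq. NaHCO3/tartrate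
Reagents that add atoms: none
Why: Nozaki–Hiyama–Kishi coupling, in which zerovalent nickel inserts into the C–I bond and the derived alkenylchromium species adds 1,2 to the aldehyde without touching esters or the vinylsilane, with the chiral sulfonamide ligand on chromium differentiating the aldehyde faces so that the new carbinol should be (S).

Step 7
Reactants: 10 (R)-2-[(1S,2E)-1-hydroxy-2-methoxy-3-(trimethylsilyl)prop-2-en-1-yl]heptadec-1-en-4-yl acetate
Product: 11 (R)-2-[(1S,2E)-1-acetoxy-2-methoxy-3-(trimethylsilyl)prop-2-en-1-yl]heptadec-1-en-4-yl acetate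
Conditions: Ac2O, pyridine, DMAP (cat.), CH2Cl2, 0 °C
Reagents that add atoms: acetic anhydride CC(=O)OC(C)=O
Why: base-mediated acylation of the secondary allylic alcohol avoids ionisation next to the enol ether and retains configuration.

Step 8
Reactants: 11 (R)-2-[(1S,2E)-1-acetoxy-2-methoxy-3-(trimethylsilyl)prop-2-en-1-yl]heptadec-1-en-4-yl acetate
Product: 12 (R)-2-[(1S,2E)-1-acetoxy-3-iodo-2-methoxyprop-2-en-1-yl]heptadec-1-en-4-yl acetate
Conditions: N-iodosuccinimide (1.05 equiv), 2,6-lutidine, MeCN, −20 to 0 °C
Reagents that add atoms: N-iodosuccinimide O=C1CCC(=O)N1I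
Why: electrophilic ipso-iododesilylation, in which iodonium attacks the silicon-bearing β-carbon of the enol ether and silicon is lost from the β-silyl oxocarbenium ion, should give the vinyl iodide with retention (iodine cis to the acetoxy carbon), the 1,1-disubstituted alkene being far less nucleophilic.

Step 9
Reactants: 12 (R)-2-[(1S,2E)-1-acetoxy-3-iodo-2-methoxyprop-2-en-1-yl]heptadec-1-en-4-yl acetate; 13 acrolein
Product: 15 (1S,4R)-6-[(2R)-2-acetoxypentadecyl]-4-hydroxy-2-methoxycyclohexa-2,5-dien-1-yl acetate, via acyclic trienol 14 (not isolated)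
Conditions: (a) CrCl2 (4 equiv), (S)-N-[2-(4-isopropyl-4,5-dihydro-1,3-oxazol-2-yl)-6-methylphenyl]methanesulfonamide, Et3N, NiCl2 (5 mol %), 13 (3 equiv), THF, 0 °C to rt; (b) filtration through Florisil under argon, evaporation of excess 13, CH2Cl2 (5 mM), second-generation Grubbs catalyst (5 mol %), 35 °C; Et3N-deactivated silica
Reagents that add atoms: none
Why: Zerovalent nickel inserts into the C–I bond of 12 and transmetalation gives an alkenylchromium species that adds 1,2 to acrolein 13 (Nozaki–Hiyama–Kishi alkenylation), making the ring C3–C4 bond; trienol 14 is then closed by ruthenium-catalysed ring-closing metathesis of its vinyl group onto the 1,1-disubstituted alkene, making the ring C5=C6 bond with loss of ethylene. The closest known reaction types are the ligand-controlled asymmetric chromium/nickel alkenylation of aldehydes and the ring-closing metathesis of a 1,7-diene to a trisubstituted cyclohexene, run here as one telescoped operation. The six-membered ring is closed in the metathesis stage (1,7-diene to cyclohexene), which requires the retained (E) geometry of the enol ether so that C4 and C1 are cis on the C2=C3 bond. The new C4 stereocentre is set in the alkenylation by the chiral sulfonamide–chromium complex (reagent control) and should be (R), which places the hydroxyl cis to the C1 acetate after ring closure. The step needs 1,2- and not 1,4-addition to acrolein, secured by the oxophilic organochromium reagent, and metathesis only at the two terminal alkenes, secured by the hindered trisubstituted enol ether being a poor metathesis partner. Both stages are neutral, so the two acetates stay in place and the bis-allylic dienol is not dehydrated to an arene.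

Compound list
1 | tetradecanal | CCCCCCCCCCCCCC=O | starting material
2 | allenylboronic acid pinacol ester (4,4,5,5-tetramethyl-2-(propa-1,2-dien-1-yl)-1,3,2-dioxaborolane) | C=C=CB1OC(C)(C)C(C)(C)O1 | starting material
3 | (R)-heptadec-1-yn-4-ol | CCCCCCCCCCCCC[C@H](CC#C)O | intermediate
4 | (R)-heptadec-1-yn-4-yl acetate | CCCCCCCCCCCCC[C@H](CC#C)OC(C)=O | intermediate
5 | (R)-2-iodoheptadec-1-en-4-yl acetate | CCCCCCCCCCCCC[C@H](CC(I)=C)OC(C)=O | intermediate
6 | (E)-2-(trimethylsilyl)vinylboronic acid pinacol ester | C[Si](C)(C)/C=C/B1OC(C)(C)C(C)(C)O1 | starting material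
7 | (E)-(2-methoxyvinyl)trimethylsilane | C[Si](C)(C)/C=C/OC | intermediate
8 | (E)-[1-methoxy-2-(trimethylsilyl)ethenyl]lithium | C[Si](C)(C)/C=C(\[Li])OC | intermediate
9 | (E)-2-methoxy-3-(trimethylsilyl)prop-2-enal | C[Si](C)(C)/C=C(\C=O)OC | intermediate
10 | (R)-2-[(1S,2E)-1-hydroxy-2-methoxy-3-(trimethylsilyl)prop-2-en-1-yl]heptadec-1-en-4-yl acetate | CCCCCCCCCCCCC[C@H](CC(=C)[C@H](O)/C(OC)=C\[Si](C)(C)C)OC(C)=O | intermediate
11 | (R)-2-[(1S,2E)-1-acetoxy-2-methoxy-3-(trimethylsilyl)prop-2-en-1-yl]heptadec-1-en-4-yl acetate | CCCCCCCCCCCCC[C@H](CC(=C)[C@H](OC(C)=O)/C(OC)=C\[Si](C)(C)C)OC(C)=O | intermediate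
12 | (R)-2-[(1S,2E)-1-acetoxy-3-iodo-2-methoxyprop-2-en-1-yl]heptadec-1-en-4-yl acetate | CCCCCCCCCCCCC[C@H](CC(=C)[C@H](OC(C)=O)/C(OC)=C\I)OC(C)=O | intermediate
13 | acrolein (prop-2-enal) | C=CC=O | starting material
14 | (R)-2-[(1S,2E,4R)-1-acetoxy-4-hydroxy-2-methoxyhexa-2,5-dien-1-yl]heptadec-1-en-4-yl acetate | CCCCCCCCCCCCC[C@H](CC(=C)[C@H](OC(C)=O)/C(OC)=C\[C@H](O)C=C)OC(C)=O | intermediate
15 | (1S,4R)-6-[(2R)-2-acetoxypentadecyl]-4-hydroxy-2-methoxycyclohexa-2,5-dien-1-yl acetate | CCCCCCCCCCCCC[C@H](CC1=C[C@@H](O)C=C(OC)[C@H]1OC(C)=O)OC(C)=O | target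

Total step count: 9. Longest linear sequence: 7 steps (steps 1, 2, 3, 6, 7, 8, 9; the branch through steps 4 and 5 joins at step 6).

Steps most likely to fail

Step 9. The alkenylchromium species carries a methoxy group anti to the metal and may lose methoxide (β-elimination to a terminal alkyne) before it adds to acrolein. Chromium residues carried into the second stage may also deactivate the ruthenium carbene. The fallback makes the same two ring bonds through palladium, where anti elimination is not available. It sets out from 12: carbonylative Stille coupling with tributyl(vinyl)stannane (Pd(PPh3)4, CO 1 atm, THF, 50 °C) should give (R)-2-[(1S,2E)-1-acetoxy-2-methoxy-4-oxohexa-2,5-dien-1-yl]heptadec-1-en-4-yl acetate F1. Corey–Bakshi–Shibata reduction of F1 (2-methyl-oxazaborolidine, catecholborane, −78 °C) should then set C4 and come back to the route at 14, which is closed to 15 with the second-generation Grubbs catalyst as in stage (b).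

Step 8. The product β-iodo enol ether is still electron-rich and acid-labile, so a second iodination or hydrolysis of the enol ether may consume it. The fallback avoids the halide altogether and forms no new compound (F0). It sets out from 11: Lewis-acid-promoted ipso-substitution of the vinylsilane by acrolein (Me2AlCl, CH2Cl2, −78 °C, Et3N quench) should give 14 directly as a mixture of C4 epimers, the trans-isomer being removed after ring closure. It comes back to the route at 14.

Step 6. Facial selectivity in the addition to the α-methoxy enal may be poor if ligand and substrate are mismatched. The fallback sets out from 5 and 9: ligand-free CrCl2/NiCl2 coupling, then chromatographic separation of 10 from its epimer (R)-2-[(1R,2E)-1-hydroxy-2-methoxy-3-(trimethylsilyl)prop-2-en-1-yl]heptadec-1-en-4-yl acetate F2. Mitsunobu inversion of F2 with acetic acid (PPh3, diisopropyl azodicarboxylate, THF, 0 °C) should give 11 directly, while 10 is acetylated as in step 7. Both streams come back to the route at 11.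

Further compounds
F1 | step 9 | (R)-2-[(1S,2E)-1-acetoxy-2-methoxy-4-oxohexa-2,5-dien-1-yl]heptadec-1-en-4-yl acetate | CCCCCCCCCCCCC[C@H](CC(=C)[C@H](OC(C)=O)/C(OC)=C\C(=O)C=C)OC(C)=O
F0 | step 8 | none | none
F2 | step 6 | (R)-2-[(1R,2E)-1-hydroxy-2-methoxy-3-(trimethylsilyl)prop-2-en-1-yl]heptadec-1-en-4-yl acetate | CCCCCCCCCCCCC[C@H](CC(=C)[C@@H](O)/C(OC)=C\[Si](C)(C)C)OC(C)=O
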